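**Retrosynthetic overview**
1. The strategy rests on C5 of ring B (the cyclohexene C3a–C4–C5–C6=C7–C7a): a quaternary carbon whose two alkenyl arms, the ring alkene C6=C7 and the exocyclic styryl group, let it be drawn from a prochiral C5(CH=CH2)2 carbon.
2. Target ⇐ Heck arylation of the C5 vinyl group ⇐ ring-closing metathesis C6=C7 between one C5 vinyl group and the C7a isopropenyl group of an all-trans cyclopentanone (ring A); ring B closes last and C5 becomes stereogenic there.
3. All-trans ring A ⇐ SmI2 opening of a C3–O γ-lactone (C4 carboxyl tied to C3) ⇐ isopropenyl addition and C1 ethylation of the lactone enone ⇐ epoxidation–lactonisation, oxidation and dehydrogenation of a cyclopentene acid.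
4. C3a–C4 ⇐ Ireland–Claisen rearrangement of the (S)-2-methylcyclopent-2-en-1-yl ester (ring A bought as 2-methylcyclopent-2-en-1-one); C4–C5 ⇐ Ireland–Claisen rearrangement of a dienyl butanoate made from pent-2-yn-1-ol.
5. Ring order: ring A (purchased), temporary lactone ring (steps 8–12), ring B (step 13).

Key step: step 13

Remark: the locants C1–C7a of the target (indene numbering; C2 ketone, C4 carboxyl-bearing carbon, C5 divinyl carbon) are used for the same atoms in all intermediates, β is the ring-A face of the C3 methyl group, and the key-step precursor and product are taken as the free acids.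

**Route**

Step 1
Reactants: 1 pent-2-yn-1-ol
Product: 3 (2Z)-3-iodopent-2-en-1-ol, via cyclic alkenylaluminate 2 (not isolated)
Conditions: NaAlH2(OCH2CH2OMe)2, THF, 0 °C → rt; then I2, THF, −78 → 0 °C
Reagents that add atoms: iodine, [I][I]
Why: Hydroalumination of the propargylic alkoxide is trans and places aluminium on C3 in a five-membered alkoxyaluminate, so iodinolysis with retention should give the Z 3-iodo allylic alcohol (hydroalumination–iodination of a propargylic alcohol), and the alkene geometry is of no consequence later.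

Step 2
Reactants: 3 (2Z)-3-iodopent-2-en-1-ol; 4 tributyl(vinyl)stannane
Product: 5 (2Z)-3-ethylpenta-2,4-dien-1-ol
Conditions: PdCl2(MeCN)2 (5 mol%), DMF, rt
Reagents that add atoms: none
Why: Stille coupling of the alkenyl iodide with the vinylstannane goes with retention under ligand-free catalysis (the divalent palladium salt is reduced in situ to zerovalent palladium) and tolerates the free allylic alcohol.

Step 3
Reactants: 5 (2Z)-3-ethylpenta-2,4-dien-1-ol; 6 butanoyl chloride
Product: 7 (2Z)-3-ethylpenta-2,4-dien-1-yl butanoate
Conditions: Et3N, DMAP (cat.), CH2Cl2, 0 °C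
Reagents that add atoms: none
Why: DMAP-catalysed O-acylation of the primary allylic alcohol by the acid chloride.

Step 4
Reactants: 7 (2Z)-3-ethylpenta-2,4-dien-1-yl butanoate
Product: 11 (±)-3-ethenyl-2,3-diethylpent-4-enoic acid, via lithium enolate 8 (not isolated), via silyl ketene acetal 9 (not isolated), via trimethylsilyl ester 10 (not isolated)
Conditions: LiN(iPr)2, THF, −78 °C; TMSCl, −78 °C → rt; aq. HCl
Reagents that add atoms: none
Why: Ireland–Claisen rearrangement, in which the silyl ketene acetal shifts [3,3] onto the trisubstituted diene terminus to form the C4–C5 bond and a quaternary carbon with two identical vinyl groups (not stereogenic), while the α-carbon is formed racemic and is planarised again in step 7.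

Step 5
Reactants: 12 2-methylcyclopent-2-en-1-one
Product: 14 (1S)-2-methylcyclopent-2-en-1-ol, via alkoxyborane 13 (not isolated)
Conditions: (R)-2-methyl-CBS-oxazaborolidine (10 mol%), catecholborane, toluene, −78 °C; then H2O
Reagents that add atoms: none
Why: Corey–Bakshi–Shibata reduction, in which the oxazaborolidine binds the enone with the α-methylalkenyl arm as the large group so that the (R)-catalyst should give the (S)-allylic alcohol by 1,2-hydride delivery, catecholborane being chosen to avoid hydroboration of the alkene.

Step 6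
Reactants: 11 (±)-3-ethenyl-2,3-diethylpent-4-enoic acid; 14 (1S)-2-methylcyclopent-2-en-1-ol
Product: 16 (1S)-2-methylcyclopent-2-en-1-yl (2RS)-3-ethenyl-2,3-diethylpent-4-enoate, via acid chloride 15 (not isolated)
Conditions: (COCl)2, DMF (cat.), CH2Cl2, 0 °C → rt; then 14, pyridine, DMAP (cat.), CH2Cl2, 0 °C → rt
Reagents that add atoms: none
Why: Acylation of the secondary allylic alcohol by the acid chloride under nucleophilic catalysis, used because the α-branched acid next to a quaternary carbon is too hindered for carbodiimide coupling; the carbinol centre is untouched and the α-epimer mixture is inconsequential.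

Step 7
Reactants: 16 (1S)-2-methylcyclopent-2-en-1-yl (2RS)-3-ethenyl-2,3-diethylpent-4-enoate
Product: 20 (2R)-3-ethenyl-2,3-diethyl-2-[(1R)-2-methylcyclopent-2-en-1-yl]pent-4-enoic acid, via lithium enolate 17 (not isolated), via silyl ketene acetal 18 (not isolated), via trimethylsilyl ester 19 (not isolated)
Conditions: LiN(iPr)2, THF, −78 → −45 °C; TMSCl, −78 °C → rt, then 60 °C; aq. HCl
Reagents that add atoms: none
Why: Ireland–Claisen rearrangement with 1,3-chirality transfer, in which kinetic deprotonation in THF should place the bulky C5 substituent cis to the cyclopentenyloxy group (away from the amide in the closed deprotonation transition state) and this ketene acetal should rearrange through the chair on the face from which the C–O bond departs (the boat would push the C5 substituent under the ring), fixing C3a (R) and the quaternary C4 (R) together.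

Step 8
Reactants: 20 (2R)-3-ethenyl-2,3-diethyl-2-[(1R)-2-methylcyclopent-2-en-1-yl]pent-4-enoic acid
Product: 22 (3R,3aS,6R,6aR)-3-ethyl-3-(3-ethylpenta-1,4-dien-3-yl)-6-hydroxy-6a-methylhexahydro-2H-cyclopenta[b]furan-2-one (cis-fused C3–O γ-lactone; C2–OH β), via epoxy acid 21 (not isolated)
Conditions: mCPBA, CH2Cl2, 0 °C; then camphorsulfonic acid (cat.), rt
Reagents that add atoms: 3-chloroperbenzoic acid, OOC(=O)c1cccc(Cl)c1
Why: Prilezhaev epoxidation of the electron-rich trisubstituted ring alkene (faster than the two monosubstituted vinyl groups) on the β face opposite the quaternary C4 substituent, then acid-catalysed 5-exo opening at the tertiary C3 by the carboxyl group with inversion, which gives the cis-fused γ-lactone, masks the acid, makes C3 non-enolisable and leaves the C2 hydroxyl.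

Step 9
Reactants: 22 hydroxy lactone
Product: 23 (3R,3aS,6aR)-3-ethyl-3-(3-ethylpenta-1,4-dien-3-yl)-6a-methyltetrahydro-2H-cyclopenta[b]furan-2,6(3H)-dione
Conditions: Dess–Martin periodinane, CH2Cl2, rt
Reagents that add atoms: none
Why: Dess–Martin oxidation of the hindered secondary alcohol to the C2 ketone under neutral conditions that leave the lactone and the vinyl groups alone.

Step 10
Reactants: 23 keto lactone
Product: 24 (3R,3aS,6aR)-3-ethyl-3-(3-ethylpenta-1,4-dien-3-yl)-6a-methyl-3a,6a-dihydro-2H-cyclopenta[b]furan-2,6(3H)-dione (C1=C7a enone)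
Conditions: 2-iodoxybenzoic acid (IBX), DMSO, 70 °C
Reagents that add atoms: none
Why: IBX dehydrogenation of the ketone, which can enolise only towards C1 because C3 is quaternary, gives the C1=C7a enone without a palladium reagent that could engage the vinyl groups.

Step 11
Reactants: 24 enone lactone; 25 isopropenylmagnesium bromide
Product: 27 (3R,3aS,4R,5S,6aR)-3,5-diethyl-3-(3-ethylpenta-1,4-dien-3-yl)-6a-methyl-4-(prop-1-en-2-yl)tetrahydro-2H-cyclopenta[b]furan-2,6(3H)-dione, via magnesium enolate 26 (not isolated)
Conditions: CuBr·SMe2 (20 mol%), THF, −78 → −40 °C; then EtI, HMPA, −40 → 0 °C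
Reagents that add atoms: ethyl iodide, ICC
Why: Copper-catalysed conjugate addition of the Grignard reagent to C7a from the convex β face of the cis-fused bicycle (anti to the C3a–C4 bond), then C-alkylation of the enolate, which cannot equilibrate to the blocked C3, by ethyl iodide anti to the new isopropenyl group (tandem conjugate addition–enolate alkylation), should set C7a and C1 trans.

Step 12
Reactants: 27 ethylated keto lactone
Product: 30 (2R)-3-ethenyl-2,3-diethyl-2-[(1R,2S,4S,5R)-4-ethyl-2-methyl-3-oxo-5-(prop-1-en-2-yl)cyclopentyl]pent-4-enoic acid, via samarium enolate 28 (not isolated), via C3-epimeric keto acid 29 (not isolated)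
Conditions: SmI2 (2.5 equiv), THF/MeOH, −78 °C; then DBU, MeOH, rt; dilute aq. citric acid
Reagents that add atoms: none
Why: Reductive cleavage of the α-acyloxy ketone by two equivalents of divalent samarium (ketyl, loss of the carboxylate, second electron transfer) frees the C4 acid and a C2–C3 enolate, and protonation followed by base equilibration of the enolisable centres C1 and C3 should converge on the thermodynamically preferred all-trans cyclopentanone.

Step 13
Reactants: 30 all-trans keto acid with the C5 divinyl carbon and the C7a isopropenyl group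
Product: 31 (1S,3S,3aR,4R,5S,7aR)-5-ethenyl-1,4,5-triethyl-3,7-dimethyl-2-oxo-2,3,3a,4,5,7a-hexahydro-1H-indene-4-carboxylic acid
Conditions: RuCl2(=CHPh)(H2IMes)(PCy3) (second-generation Grubbs catalyst, 10 mol%), toluene (2 mM), 80 °C, argon sparge
Reagents that add atoms: none
Why: The ruthenium benzylidene exchanges onto either C5 vinyl group (the 1,1-disubstituted isopropenyl group does not initiate), and the resulting alkylidene adds across the isopropenyl C=C through a ruthenacyclobutane that collapses with loss of ethylene to the trisubstituted C6=C7 bond; this is ring-closing olefin metathesis used as a diastereotopic-group-selective desymmetrisation of a divinyl quaternary carbon, a known way to all-carbon quaternary stereocentres. Ring B is closed as a six-membered carbocycle, trans-fused to ring A, at a bond remote from the C3a–C7a fusion, and the adjacent quaternary carbons C4 and C5 favour the reactive gauche rotamer about C4–C5. C5 is the only new stereocentre and is set by which vinyl group becomes C6, under control of the neighbouring C4 centre (and through it C3a) in a chair-like closure in which C4 holds its ethyl group axial (α) and its carboxyl group equatorial (β). Because alkylidene exchange between the two vinyl groups should be faster than closure onto the hindered isopropenyl group, the irreversible closure is the selecting event. The step needs the vinyl group whose closure leaves the C5 ethyl group pseudoequatorial and the spectator vinyl group pseudoaxial on the β face, cis to CO2H and syn only to the axial H3a; what the substrate offers is the smaller demand of the flat vinyl group relative to ethyl in that site, a bias expected to be modest, so the C5 epimer ratio is the main uncertainty of the route. No other olefin pair can close a ring, and the free acid and the ketone are tolerated by the ruthenium catalyst.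

Step 14
Reactants: 31 C5-vinyl bicyclic acid; 32 iodobenzene
Product: 33 (1S,3S,3aR,4R,5S,7aR)-1,4,5-triethyl-3,7-dimethyl-2-oxo-5-[(E)-2-phenylethenyl]-2,3,3a,4,5,7a-hexahydro-1H-indene-4-carboxylic acid (target)
Conditions: Pd(OAc)2 (10 mol%), n-Bu4NCl, NaHCO3, DMF, 80 °C; mild acid work-up
Reagents that add atoms: none
Why: Mizoroki–Heck arylation under Jeffery conditions, in which phenylpalladium iodide adds to the terminal vinyl carbon and, because C5 is quaternary, the only syn β-hydrogens are benzylic, so elimination should give the E-styrene without double-bond migration while the trisubstituted ring alkene stays inert.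

**Compound list**
1 | pent-2-yn-1-ol | CCC#CCO | starting material
2 | cyclic sodium alkenylaluminate of 1 (Al on C3, alkoxide O on Al) | CCC1=CCO[Al-]1(OCCOC)OCCOC.[Na+] | intermediate
3 | (2Z)-3-iodopent-2-en-1-ol | CC/C(I)=C/CO | intermediate
4 | tributyl(vinyl)stannane | C=C[Sn](CCCC)(CCCC)CCCC | starting material
5 | (2Z)-3-ethylpenta-2,4-dien-1-ol | OC/C=C(/CC)C=C | intermediate
6 | butanoyl chloride | CCCC(=O)Cl | starting material
7 | (2Z)-3-ethylpenta-2,4-dien-1-yl butanoate | CCCC(=O)OC/C=C(/CC)C=C | intermediate
8 | lithium enolate of 7 | CCC=C(O[Li])OC/C=C(/CC)C=C | intermediate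
9 | trimethylsilyl ketene acetal of 7 | CCC=C(O[Si](C)(C)C)OC/C=C(/CC)C=C | intermediate
10 | trimethylsilyl 3-ethenyl-2,3-diethylpent-4-enoate | CCC(C(=O)O[Si](C)(C)C)C(CC)(C=C)C=C | intermediate
11 | (±)-3-ethenyl-2,3-diethylpent-4-enoic acid | CCC(C(=O)O)C(CC)(C=C)C=C | intermediate
12 | 2-methylcyclopent-2-en-1-one | CC1=CCCC1=O | starting material
13 | 2-{[(1S)-2-methylcyclopent-2-en-1-yl]oxy}-1,3,2-benzodioxaborole | CC1=CCC[C@@H]1OB1Oc2ccccc2O1 | intermediate
14 | (1S)-2-methylcyclopent-2-en-1-ol | CC1=CCC[C@@H]1O | intermediate
15 | 3-ethenyl-2,3-diethylpent-4-enoyl chloride | CCC(C(=O)Cl)C(CC)(C=C)C=C | intermediate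
16 | (1S)-2-methylcyclopent-2-en-1-yl (2RS)-3-ethenyl-2,3-diethylpent-4-enoate | CCC(C(=O)O[C@H]1CCC=C1C)C(CC)(C=C)C=C | intermediate
17 | lithium enolate of 16 (C5 substituent cis to the cyclopentenyloxy group, ethyl cis to O–Li) | [Li]O/C(O[C@H]1CCC=C1C)=C(\CC)C(CC)(C=C)C=C | intermediate
18 | (E)-trimethylsilyl ketene acetal of 16 (C5 substituent cis to the cyclopentenyloxy group) | C[Si](C)(C)O/C(O[C@H]1CCC=C1C)=C(\CC)C(CC)(C=C)C=C | intermediate
19 | trimethylsilyl ester of 20 | CC1=CCC[C@H]1[C@@](CC)(C(=O)O[Si](C)(C)C)C(CC)(C=C)C=C | intermediate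
20 | (2R)-3-ethenyl-2,3-diethyl-2-[(1R)-2-methylcyclopent-2-en-1-yl]pent-4-enoic acid | CC1=CCC[C@H]1[C@@](CC)(C(=O)O)C(CC)(C=C)C=C | intermediate
21 | β-epoxide of 20 (C2–C3 epoxide trans to the C3a–C4 bond) | C[C@@]12O[C@@H]1CC[C@H]2[C@@](CC)(C(=O)O)C(CC)(C=C)C=C | intermediate
22 | (3R,3aS,6R,6aR)-3-ethyl-3-(3-ethylpenta-1,4-dien-3-yl)-6-hydroxy-6a-methylhexahydro-2H-cyclopenta[b]furan-2-one | O=C1O[C@@]2(C)[C@H](O)CC[C@H]2[C@]1(CC)C(CC)(C=C)C=C | intermediate
23 | (3R,3aS,6aR)-3-ethyl-3-(3-ethylpenta-1,4-dien-3-yl)-6a-methyltetrahydro-2H-cyclopenta[b]furan-2,6(3H)-dione | O=C1O[C@@]2(C)C(=O)CC[C@H]2[C@]1(CC)C(CC)(C=C)C=C | intermediate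
24 | (3R,3aS,6aR)-3-ethyl-3-(3-ethylpenta-1,4-dien-3-yl)-6a-methyl-3a,6a-dihydro-2H-cyclopenta[b]furan-2,6(3H)-dione | O=C1O[C@@]2(C)C(=O)C=C[C@H]2[C@]1(CC)C(CC)(C=C)C=C | intermediate
25 | isopropenylmagnesium bromide | CC(=C)[Mg]Br | starting material
26 | bromomagnesium C1=C2 enolate after isopropenyl addition to 24 | O=C1O[C@@]2(C)C(O[Mg]Br)=C[C@H](C(C)=C)[C@H]2[C@]1(CC)C(CC)(C=C)C=C | intermediate
27 | (3R,3aS,4R,5S,6aR)-3,5-diethyl-3-(3-ethylpenta-1,4-dien-3-yl)-6a-methyl-4-(prop-1-en-2-yl)tetrahydro-2H-cyclopenta[b]furan-2,6(3H)-dione | O=C1O[C@@]2(C)C(=O)[C@@H](CC)[C@H](C(C)=C)[C@H]2[C@]1(CC)C(CC)(C=C)C=C | intermediate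
28 | bis(diiodosamarium) C2–C3 enolate carboxylate from 27 | CC[C@@H]1C(O[Sm](I)I)=C(C)[C@@H]([C@H]1C(C)=C)[C@@](CC)(C(=O)O[Sm](I)I)C(CC)(C=C)C=C | intermediate
29 | C3 epimer of 30 (C3 methyl cis to the C3a substituent) | CC[C@@H]1C(=O)[C@H](C)[C@@H]([C@H]1C(C)=C)[C@@](CC)(C(=O)O)C(CC)(C=C)C=C | intermediate
30 | (2R)-3-ethenyl-2,3-diethyl-2-[(1R,2S,4S,5R)-4-ethyl-2-methyl-3-oxo-5-(prop-1-en-2-yl)cyclopentyl]pent-4-enoic acid | CC[C@@H]1C(=O)[C@@H](C)[C@@H]([C@H]1C(C)=C)[C@@](CC)(C(=O)O)C(CC)(C=C)C=C | intermediate
31 | (1S,3S,3aR,4R,5S,7aR)-5-ethenyl-1,4,5-triethyl-3,7-dimethyl-2-oxo-2,3,3a,4,5,7a-hexahydro-1H-indene-4-carboxylic acid | CC[C@@H]1C(=O)[C@@H](C)[C@H]2[C@H]1C(C)=C[C@@](C=C)(CC)[C@]2(CC)C(=O)O | intermediate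
32 | iodobenzene | Ic1ccccc1 | starting material
33 | (1S,3S,3aR,4R,5S,7aR)-1,4,5-triethyl-3,7-dimethyl-2-oxo-5-[(E)-2-phenylethenyl]-2,3,3a,4,5,7a-hexahydro-1H-indene-4-carboxylic acid | CC[C@@H]1C(=O)[C@@H](C)[C@H]2[C@H]1C(C)=C[C@@](/C=C/c1ccccc1)(CC)[C@]2(CC)C(=O)O | target

**Step count**
Total: 14 steps. Longest linear sequence: 13 steps (steps 1–4 and 6–14, from pent-2-yn-1-ol); step 5 is a one-step branch.

**Steps most likely to fail**

1. Step 13 (key step). The irreversible ring closure may discriminate poorly between the two diastereotopic vinyl groups, so that the C5 epimer is co-formed; loading of ruthenium on the neopentyl-type vinyl groups may also be slow. The fallback moves the choice of vinyl group to a separable, reversible tethering event. It sets out from 30: iodolactonisation (I2, NaHCO3, MeCN/H2O, 0 °C; 5-exo attack of the C4 carboxylate on a C5 vinyl group, expected to outrun 6-exo attack on the isopropenyl group) would give the γ-iodolactone with the untouched vinyl group cis to C3a, F1, and its C5 epimer, F2. The two are separated by chromatography, and F2 is returned to 30 with Zn in AcOH (reductive β-elimination). F1 has only the correct vinyl group left and is closed with the same ruthenium catalyst to the tricyclic iodolactone F3. Zn in AcOH then regenerates the vinyl group and the acid, and the route is rejoined at 31.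

2. Step 7. Deprotonation of the hindered α-CH may be slow or may give both ketene acetal geometries, which would erode the C4 configuration (C3a is secured by chirality transfer); the congested chair may also compete with a boat. The fallback replaces sterically biased kinetic enolisation of the epimer mixture by stereospecific, reagent-controlled enolisation of single epimers. It sets out from 16: the α-epimers, the (2S) ester F4 and the (2R) ester F5, are separated by preparative HPLC. Each is deprotonated with the enantiomer of a chelating chiral lithium amide that is matched to it (identified by a trial silylation), so that both converge on ketene acetal 18. Rearrangement and hydrolysis then rejoin the route at 20.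

3. Step 11. C-ethylation of the magnesium enolate may be sluggish, with proton transfer and over-alkylation at C1, or the organocopper species may reductively remove the α'-acyloxy group. The fallback installs the ethyl group on the enone before the conjugate addition. It sets out from 24: α-iodination (I2, pyridine, CH2Cl2) would give the 2-iodo enone lactone F6. B-alkyl Suzuki–Miyaura coupling with Et3B (PdCl2(dppf), AsPh3, Cs2CO3, DMF/THF/H2O) gives the C1-ethyl enone lactone F7. Copper-catalysed addition of 25 in the presence of TMSCl (CuBr·SMe2, THF, −78 °C) gives the trimethylsilyl enol ether F8. Hydrolysis (aq. HCl) gives 27 together with any C1 epimer F9, which is equilibrated with DBU (C1 is the only enolisable centre), and the route is rejoined at 27.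

**Further compounds**
F1 | step 13 | γ-iodolactone of 30 (C4 carboxyl closed on one C5 vinyl group; free vinyl group cis to C3a; iodomethyl carbon as epimer mixture) | CC[C@@H]1C(=O)[C@@H](C)[C@@H]([C@H]1C(C)=C)[C@@]2(CC)C(=O)OC(C[I])[C@@]2(CC)C=C
F2 | step 13 | C5 epimer of F1 (free vinyl group trans to C3a) | CC[C@@H]1C(=O)[C@@H](C)[C@@H]([C@H]1C(C)=C)[C@@]2(CC)C(=O)OC(C[I])[C@]2(CC)C=C
F3 | step 13 | tricyclic iodolactone (ring B closed; γ-lactone cis-fused across C4–C5) | CC[C@@H]1C(=O)[C@@H](C)[C@H]2[C@H]1C(C)=C[C@@]3(CC)[C@]2(CC)C(=O)OC3C[I]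
F4 | step 7 | (1S)-2-methylcyclopent-2-en-1-yl (2S)-3-ethenyl-2,3-diethylpent-4-enoate | CC[C@H](C(=O)O[C@H]1CCC=C1C)C(CC)(C=C)C=C
F5 | step 7 | (1S)-2-methylcyclopent-2-en-1-yl (2R)-3-ethenyl-2,3-diethylpent-4-enoate | CC[C@@H](C(=O)O[C@H]1CCC=C1C)C(CC)(C=C)C=C
F6 | step 11 | 2-iodo enone lactone (iodine on C1 of 24) | O=C1O[C@@]2(C)C(=O)C(I)=C[C@H]2[C@]1(CC)C(CC)(C=C)C=C
F7 | step 11 | C1-ethyl enone lactone | O=C1O[C@@]2(C)C(=O)C(CC)=C[C@H]2[C@]1(CC)C(CC)(C=C)C=C
F8 | step 11 | trimethylsilyl enol ether (C1=C2) of 27 | O=C1O[C@@]2(C)C(O[Si](C)(C)C)=C(CC)[C@H](C(C)=C)[C@H]2[C@]1(CC)C(CC)(C=C)C=C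
F9 | step 11 | C1 epimer of 27 (ethyl cis to isopropenyl) | O=C1O[C@@]2(C)C(=O)[C@H](CC)[C@H](C(C)=C)[C@H]2[C@]1(CC)C(CC)(C=C)C=C
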